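## Retrosynthetic overview
1. Colleterpenol comes from the macrocyclic C15 tertiary pinacol boronate (C–B to C–OH with retention). Boron marks the site where water quenches the C15 cation in the biosynthesis.
2. The only ring (14-membered) closes through the C1–C14 bond, as in the 1,14-cyclisation of hexaprenyl diphosphate. A C1 allyl cation equivalent (π-allylpalladium from an allylic carbamate) is attacked by the C14=C15 π bond of an alkenyl boronate complex. The charge at C15 is quenched by 1,2-shift of the homogeranyl group from boron, which forms C15–C16.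
3. The boronate complex comes from a C19 (E)-vinyl iodide (C1–C15 plus four methyl groups) and the C11 homogeranyl pinacol boronate.
4. The vinyl iodide comes from (E,E)-farnesol (ω-oxidation, then bromide) and but-2-yne (C12–C13 bond), followed by syn-hydrozirconation and iodination. The boronate comes from geranyl bromide and CH2(Bpin)2.
5. Ring order: one ring closure, in the last C–C bond-forming operation, which also sets both stereocentres.

Assumption: positions follow the hexaprenyl chain (C1–C24; target = 14R,15S); the sense of induction of BINAP in step 7 cannot be predicted, so the first run decides which enantiomer is used.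

## Route

Step 1
Reactants: 1 (2E,6E)-farnesol; 2 N,N-diisopropylcarbamoyl chloride
Product: 3 (2E,6E)-farnesyl N,N-diisopropylcarbamate
Conditions: 2 (1.3 equiv), Et3N (1.5 equiv), CH2Cl2, reflux, 24 h
Reagents that add atoms: N,N-diisopropylcarbamoyl chloride (2), CC(C)N(C(C)C)C(=O)Cl
Why: Carbamoylation (acyl substitution) of the primary allylic alcohol gives a hindered carbamate that withstands oxidants, organolithiums and Cp2Zr(H)Cl yet can later be ionised by zerovalent palladium, so one group serves as both protecting group and leaving group; no stereocentre is formed.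

Step 2
Reactants: 3 (2E,6E)-farnesyl N,N-diisopropylcarbamate
Product: 4 (2E,6E,10E)-12-hydroxyfarnesyl N,N-diisopropylcarbamate
Conditions: SeO2 (0.2 equiv), t-BuOOH (3 equiv), 2-hydroxybenzoic acid (0.1 equiv), CH2Cl2, 0→23 °C, 20 h
Reagents that add atoms: SeO2 (catalytic oxygen carrier), O=[Se]=O; tert-butyl hydroperoxide (terminal oxygen source), CC(C)(C)OO
Why: Catalytic SeO2 allylic oxidation (ene reaction, then [2,3]-sigmatropic shift) attacks the most electron-rich and least hindered terminal isopropylidene and gives the (E)-allylic alcohol, because the 2,3-alkene is deactivated by the allylic carbamate.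

Step 3
Reactants: 4 (2E,6E,10E)-12-hydroxyfarnesyl N,N-diisopropylcarbamate
Product: 5 (2E,6E,10E)-12-bromofarnesyl N,N-diisopropylcarbamate
Conditions: PBr3 (0.4 equiv), Et2O, 0 °C, 30 min
Reagents that add atoms: phosphorus tribromide, BrP(Br)Br
Why: Bromination of the primary allylic alcohol through its phosphite ester (SN2) keeps the 10E geometry and leaves the carbamate untouched.

Step 4
Reactants: 5 (2E,6E,10E)-12-bromofarnesyl N,N-diisopropylcarbamate; 6 but-2-yne
Product: 8 (2E,6E,10E)-3,7,11-trimethylhexadeca-2,6,10-trien-14-yn-1-yl N,N-diisopropylcarbamate, via but-2-ynyllithium 7 (not isolated)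
Conditions: 6 (2 equiv), n-BuLi (1.5 equiv), TMEDA (1.5 equiv), THF, −20 °C, 1 h; then 5, −78→0 °C
Reagents that add atoms: but-2-yne (6), CC#CC
Why: Propargylic lithiation of but-2-yne followed by SN2 alkylation of the primary allylic bromide forms C12–C13 and installs C13–C15 plus the C15 methyl group as the only alkyne; excess but-2-yne consumes all n-BuLi, so the carbamate is not lithiated.

Step 5
Reactants: 8 (2E,6E,10E)-3,7,11-trimethylhexadeca-2,6,10-trien-14-yn-1-yl N,N-diisopropylcarbamate
Product: 10 (2E,6E,10E,14E)-15-iodo-3,7,11-trimethylhexadeca-2,6,10,14-tetraen-1-yl N,N-diisopropylcarbamate, via alkenylzirconocene chloride 9 (not isolated)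
Conditions: Cp2Zr(H)Cl (1.6 equiv), THF, 23→40 °C, 2 h, dark; then I2 (1.6 equiv), −78→0 °C; the minor 14-iodo isomer is removed by chromatography
Reagents that add atoms: iodine, [I][I]
Why: Syn-hydrozirconation of the only alkyne (trisubstituted alkenes and the carbamate are inert), with excess Cp2Zr(H)Cl equilibrating zirconium to the less hindered methyl-bearing C15 (about 9:1), followed by iodinolysis with retention, places iodine trans to C13, and this alkene geometry determines the C14/C15 relative configuration in step 7.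

Step 6
Reactants: 11 geranyl bromide; 12 bis(pinacolato)diborylmethane
Product: 14 homogeranyl pinacol boronate, via sodium borylmethanide 13 (not isolated)
Conditions: 12 (1.3 equiv), NaOt-Bu (1.5 equiv), THF, 23 °C, 15 min; then 11, 23 °C, 3 h
Reagents that add atoms: bis(pinacolato)diborylmethane (12), CC1(C)OB(CB2OC(C)(C)C(C)(C)O2)OC1(C)C
Why: In this alkoxide-induced deborylative alkylation, NaOt-Bu removes one boryl group of 12 to give the boron-stabilised carbanion 13, which displaces the primary allylic bromide by SN2 with retention of the E-alkene; no stereocentre is formed.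

Step 7
Reactants: 10 (2E,6E,10E,14E)-15-iodo-3,7,11-trimethylhexadeca-2,6,10,14-tetraen-1-yl N,N-diisopropylcarbamate; 14 homogeranyl pinacol boronate
Product: 18 colleterpenol, via alkenyllithium 15 (not isolated), via lithium boronate complex 16 (not isolated), via tertiary pinacol boronate 17 (not isolated)
Conditions: t-BuLi (2.0 equiv), THF, −78 °C, 20 min; 14 (1.05 equiv), −78→0 °C; syringe pump (12 h) into Pd2(dba)3 (5 mol %), BINAP [2,2'-bis(diphenylphosphino)-1,1'-binaphthyl] (12 mol %, the enantiomer that gives (14R,15R)-17), THF, 45 °C, final 1 mM; then 3 M NaOH, 30% H2O2, 0→23 °C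
Reagents that add atoms: homogeranyl pinacol boronate (14), CC(C)=CCC/C(C)=C/CCB1OC(C)(C)C(C)(C)O1; hydrogen peroxide, OO
Why: Proposed new method: zerovalent palladium ionises the allylic carbamate to a C1–C3 π-allyl cation equivalent, which is attacked at its unhindered CH2 terminus (C1) by the only strongly nucleophilic alkene present, the C14=C15 bond of boronate complex 16; the charge building at C15 is quenched by antiperiplanar 1,2-migration of the homogeranyl group from boron, so C1 and C16 add anti across the (Z)-alkenyl boronate and set the C14/C15 relative configuration stereospecifically, the BINAP-bound palladium selects the Si face of C14 (absolute configuration), and NaOH/H2O2 replaces boron by OH with retention; the closest known reactions are the palladium- or iridium-π-allyl-triggered allylation/1,2-metalate rearrangement of indolyl and trisubstituted alkenyl boronate complexes (three-component conjunctive coupling) and the Tsuji–Trost macrocyclisation.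

## Compound list
1 | (2E,6E)-farnesol | CC(C)=CCC/C(C)=C/CC/C(C)=C/CO | starting material
2 | N,N-diisopropylcarbamoyl chloride | CC(C)N(C(C)C)C(=O)Cl | starting material
3 | (2E,6E)-3,7,11-trimethyldodeca-2,6,10-trien-1-yl N,N-diisopropylcarbamate | CC(C)=CCC/C(C)=C/CC/C(C)=C/COC(=O)N(C(C)C)C(C)C | intermediate
4 | (2E,6E,10E)-12-hydroxy-3,7,11-trimethyldodeca-2,6,10-trien-1-yl N,N-diisopropylcarbamate | OC/C(C)=C/CC/C(C)=C/CC/C(C)=C/COC(=O)N(C(C)C)C(C)C | intermediate
5 | (2E,6E,10E)-12-bromo-3,7,11-trimethyldodeca-2,6,10-trien-1-yl N,N-diisopropylcarbamate | BrC/C(C)=C/CC/C(C)=C/CC/C(C)=C/COC(=O)N(C(C)C)C(C)C | intermediate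
6 | but-2-yne | CC#CC | starting material
7 | but-2-yn-1-yllithium | [Li]CC#CC | intermediate
8 | (2E,6E,10E)-3,7,11-trimethylhexadeca-2,6,10-trien-14-yn-1-yl N,N-diisopropylcarbamate | CC#CCC/C(C)=C/CC/C(C)=C/CC/C(C)=C/COC(=O)N(C(C)C)C(C)C | intermediate
9 | (14E)-15-[chlorobis(cyclopentadienyl)zirconio] analogue of 10, Zr trans to C13 (Cp rings drawn σ-bound) | Cl[Zr](C1C=CC=C1)(C1C=CC=C1)/C(C)=C/CC/C(C)=C/CC/C(C)=C/CC/C(C)=C/COC(=O)N(C(C)C)C(C)C | intermediate
10 | (2E,6E,10E,14E)-15-iodo-3,7,11-trimethylhexadeca-2,6,10,14-tetraen-1-yl N,N-diisopropylcarbamate (iodine trans to C13) | I/C(C)=C/CC/C(C)=C/CC/C(C)=C/CC/C(C)=C/COC(=O)N(C(C)C)C(C)C | intermediate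
11 | geranyl bromide, (2E)-1-bromo-3,7-dimethylocta-2,6-diene | CC(C)=CCC/C(C)=C/CBr | starting material
12 | bis(pinacolato)diborylmethane, CH2(Bpin)2 | CC1(C)OB(CB2OC(C)(C)C(C)(C)O2)OC1(C)C | starting material
13 | sodium (4,4,5,5-tetramethyl-1,3,2-dioxaborolan-2-yl)methanide | [Na+].[CH2-]B1OC(C)(C)C(C)(C)O1 | intermediate
14 | 2-[(3E)-4,8-dimethylnona-3,7-dien-1-yl]-4,4,5,5-tetramethyl-1,3,2-dioxaborolane | CC(C)=CCC/C(C)=C/CCB1OC(C)(C)C(C)(C)O1 | intermediate
15 | (14Z)-15-lithio analogue of 10 (lithium trans to C13) | [Li]/C(C)=C/CC/C(C)=C/CC/C(C)=C/CC/C(C)=C/COC(=O)N(C(C)C)C(C)C | intermediate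
16 | lithium (alkenyl)(homogeranyl)pinacolatoborate, boron on C15 and trans to C13, carbamate at C1 | [Li+].CC(C)=CCC/C(C)=C/CC[B-]1(OC(C)(C)C(C)(C)O1)/C(C)=C/CC/C(C)=C/CC/C(C)=C/CC/C(C)=C/COC(=O)N(C(C)C)C(C)C | intermediate
17 | 2-{(2R,5E)-6,10-dimethyl-2-[(1R,3E,7E,11E)-4,8,12-trimethylcyclotetradeca-3,7,11-trien-1-yl]undeca-5,9-dien-2-yl}-4,4,5,5-tetramethyl-1,3,2-dioxaborolane (14R,15R) | CC(C)=CCC/C(C)=C/CC[C@](C)(B2OC(C)(C)C(C)(C)O2)[C@H]1C/C=C(\C)CC/C=C(\C)CC/C=C(\C)CC1 | intermediate
18 | colleterpenol, (2S,5E)-6,10-dimethyl-2-[(1R,3E,7E,11E)-4,8,12-trimethylcyclotetradeca-3,7,11-trien-1-yl]undeca-5,9-dien-2-ol (14R,15S) | CC(C)=CCC/C(C)=C/CC[C@](C)(O)[C@H]1C/C=C(\C)CC/C=C(\C)CC/C=C(\C)CC1 | target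

## Step count and risks
Total steps: 7. Longest linear sequence: 6 (steps 1, 2, 3, 4, 5, 7).

**Step 7 (highest risk).** The π-allylpalladium may transmetalate with the boronate and give a Suzuki-type 1,4-diene instead of triggering migration. Ionisation of the trisubstituted allylic carbamate may be slow. Oligomers may compete with ring closure, and face selection at C14 may be poor.

The fallback sets out from 16 (made as in step 7) and returns at 18. It separates the stereodefining migration from the ring closure and closes the same C1–C14 bond with reversed polarity.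
- 16 is treated with N-(phenylthio)saccharin and 10 mol % of (S)-4-(diisopropylamino)-3,5-dimethyl-4,5-dihydro-3H-dinaphtho[2,1-d:1',2'-f][1,3,2]diazaphosphepine 4-selenide (C28H32N3PSe) at −60 °C. This is a Lewis-base-catalysed enantioselective carbosulfenylation with 1,2-boronate migration. The catalyst antipode is chosen so that sulfur enters on the Si face of C14. The product is β-phenylthio tertiary boronate F1.
- NaBO3·4H2O in THF/water gives hydroxy sulfide F2.
- Me3OBF4 in CH2Cl2 gives S-methylsulfonium tetrafluoroborate F3, which aqueous NaOH closes with inversion at C14 to cis-14,15-epoxide F4.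
- Pd(PPh3)4 and PhSO2Na in THF/MeOH exchange the carbamate for a sulfone and give epoxy phenyl sulfone F5.
- n-BuLi (THF, 1 mM, −78→23 °C) makes the C1 sulfonyl carbanion open the epoxide at the secondary C14. This second inversion puts C1 where sulfur stood and gives macrocyclic hydroxy sulfone F6.
- PdCl2(dppp) with LiHBEt3 in THF at 0 °C removes the sulfone and gives 18.

**Step 5.** The 15- versus 14-zirconation ratio (about 9:1) may be lower, and the iodides may be hard to separate. The fallback sets out from 5 (bypassing step 4 as well) and returns at 10. It builds the trisubstituted alkene by olefination instead of alkyne hydrometalation.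
- 5 is alkylated with the lithium anion of acetonitrile (THF, −78 °C) to give nitrile F7.
- i-Bu2AlH (toluene, −78 °C), then mild acid, gives aldehyde F8.
- A boron-Wittig reaction with 1,1-bis(pinacolboryl)ethane and lithium 2,2,6,6-tetramethylpiperidide (THF, −78→23 °C) proceeds by syn B–O elimination through the less crowded arrangement. It gives (Z)-alkenyl pinacol boronate F9, with boron trans to C13.
- NaOH, then I2, in THF replaces boron by iodine with retention and gives 10.

**Step 6.** The alkoxide may etherify or eliminate geranyl bromide, and SN2' attack is possible. The fallback sets out from 11 and returns at 14. It inserts the CH2 group into an allylboronate instead of alkylating a boryl carbanion.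
- 11 and B2pin2 with Pd2(dba)3 (2.5 mol %) in THF at 60 °C give geranyl pinacol boronate F10.
- LiCH2Cl (from BrCH2Cl and n-BuLi, THF, −78 °C) adds to boron to give chloromethyl boronate complex F11.
- On warming, F11 undergoes Matteson 1,2-migration of the geranyl group and gives 14.

## Further compounds
F1 | step 7 | β-phenylthio tertiary boronate (14S,15R) | CC(C)=CCC/C(C)=C/CC[C@](C)(B1OC(C)(C)C(C)(C)O1)[C@@H](Sc1ccccc1)CC/C(C)=C/CC/C(C)=C/CC/C(C)=C/COC(=O)N(C(C)C)C(C)C
F2 | step 7 | hydroxy sulfide (14S,15S) | CC(C)=CCC/C(C)=C/CC[C@](C)(O)[C@@H](Sc1ccccc1)CC/C(C)=C/CC/C(C)=C/CC/C(C)=C/COC(=O)N(C(C)C)C(C)C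
F3 | step 7 | S-methylsulfonium tetrafluoroborate | CC(C)=CCC/C(C)=C/CC[C@](C)(O)[C@@H]([S+](C)c1ccccc1)CC/C(C)=C/CC/C(C)=C/CC/C(C)=C/COC(=O)N(C(C)C)C(C)C.F[B-](F)(F)F
F4 | step 7 | cis-14,15-epoxide (14R,15S) | CC(C)=CCC/C(C)=C/CC[C@]1(C)O[C@@H]1CC/C(C)=C/CC/C(C)=C/CC/C(C)=C/COC(=O)N(C(C)C)C(C)C
F5 | step 7 | epoxy phenyl sulfone | CC(C)=CCC/C(C)=C/CC[C@]1(C)O[C@@H]1CC/C(C)=C/CC/C(C)=C/CC/C(C)=C/CS(=O)(=O)c1ccccc1
F6 | step 7 | macrocyclic hydroxy sulfone (C14 and C15 as in 18, C1 epimers) | CC(C)=CCC/C(C)=C/CC[C@](C)(O)[C@H]1C(S(=O)(=O)c2ccccc2)/C=C(\C)CC/C=C(\C)CC/C=C(\C)CC1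
F7 | step 5 | nitrile | N#CCC/C(C)=C/CC/C(C)=C/CC/C(C)=C/COC(=O)N(C(C)C)C(C)C
F8 | step 5 | aldehyde | O=CCC/C(C)=C/CC/C(C)=C/CC/C(C)=C/COC(=O)N(C(C)C)C(C)C
F9 | step 5 | (Z)-alkenyl pinacol boronate | CC1(C)OB(OC1(C)C)/C(C)=C/CC/C(C)=C/CC/C(C)=C/CC/C(C)=C/COC(=O)N(C(C)C)C(C)C
F10 | step 6 | geranyl pinacol boronate | CC(C)=CCC/C(C)=C/CB1OC(C)(C)C(C)(C)O1
F11 | step 6 | chloromethyl boronate complex | [Li+].ClC[B-]1(C/C=C(\C)CCC=C(C)C)OC(C)(C)C(C)(C)O1
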